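The earlier runs and the new flask are calculated for an exercise, and the scatter is random.

**The target's age.** The target, the kinetic product here, appears first and its isomer lags, so I ask how old the target in a flask is when it is read.

| setting | Tuesday's | autumn | winter |
|---|---|---|---|
| substrate | 2.4 M | 2.0 M | 3.0 M |
| free catalyst | 100 mM | 100 mM | 100 mM |
| remark | run made earlier |  |  |
| time |  | 50 min | 80 min |

Tuesday's run (percent of the substrate charged)

| time / min | target / % | isomer of the product / % |
|---|---|---|
| 3.00 | 13 | 1 |
| 5.00 | 15 | 0 |
| 10.0 | 29 | 3 |
| 20.0 | 45 | 16 |
| 40.0 | 46 | 50 |

(each reading ± 1.5 percentage points)

- the winner by share of target in all that became target or isomer of the product; "neither" if no more than 2 percentage points parts them (autumn / winter / neither)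
- share of target in all that became target or isomer of the product, autumn
- share of target in all that became target or isomer of the product, winter

- the share counts what is present at the end, not what went on to other products

**Two times.** On Tuesday the target readings at 20.0 min and 40.0 min average 45.5 %, while isomer gains 34 percentage points between them. This is a mean of two scattered end readings, not a plateau, since target may rise and fall between them. Dividing that mean by the isomer's gain per minute gives a rough reading of the target's lifetime against isomerisation 26.8 min. The second time is the target's mean age. Tuesday's first 20.0 min turn over 0.0732 M/min, so I take feeding as even, lasting 27.3 min in autumn and 41.0 min in winter. Mean age is then the reading time less half the feeding time: 36.3 min in autumn, 59.5 min in winter.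

**My reckoning.** I take the share as exp(−age/lifetime), which gives 25.7 % for autumn and 10.8 % for winter. Summing portion by portion instead of using the mean moves autumn to 26.9 %.

**The forecast.** It names autumn, with 18 % (4 % to 40 %) for autumn and 9 % (1 % to 28 %) for winter, holding that “Winter has longer after exhaustion”. My autumn figure stands above its value, and so does my winter figure.

**The flask.** The winner is autumn: autumn gives 34.0 %, winter 22.0 %.

    substrate + free catalyst → catalyst intermediate (k = 43.0 /M/min)
    catalyst intermediate ⇌ free catalyst + target (K = 0.830 M, k = 0.800 /min)
    catalyst intermediate + target → spent catalyst (k = 0.0130 /M/min)
    target ⇌ isomer of the product (K = 7.70, k = 0.0340 /min)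
    target → over-reaction product (k = 2.80 × 10⁻⁵ /min)

**Age again.** The main reason for autumn's share is the hour of the reading: autumn gives 34.0 % at 50 min, but 11.4 % at 500 min. Autumn read at 20 min still holds 22.0 % of its substrate, so its feeding is unfinished, and with even feeding I take its mean age as 10.0 min. The lifetime then gives 68.9 %, and that flask holds a share of 72.3 %.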